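The seven-membered ring (C3a–C4–C5–C6–C7–C8–C8a, azulene numbering) is closed last at C6–C7. The step exploits the C8–C7=C6(CH3)–C5 allylic unit: at the enone level, C7 is the α-carbon of a C8 methyl ketone and the C6 methyl is a masked terminal alkyne carbon. A gold-catalysed 7-exo-dig Conia-ene-type attack of the silyl enol ether of an acetyl group at C8a on a C4 homopropargyl arm, then alkene migration into conjugation, forms the trans-fused cycloheptenone with its trisubstituted alkene in one operation. The precursor is a trans-2,3-disubstituted cyclopentanol from an enantioselective conjugate addition–aldol sequence on 3-methylcyclopent-2-enone.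

Key step: step 9

Remark: all intermediates carry the azulene numbers of the target (five-membered ring C1, C2, C3, C3a, C8a; seven-membered ring C3a, C4 to C8, C8a); the enantiomer of the chiral NHC ligand in step 1 is chosen to give the (S)-configured quaternary carbon, and compounds 13 and 21 are taken as commercial.

Step 1
Reactants: 1 3-methylcyclopent-2-en-1-one; 2 ethynyl(trimethyl)silane
Product: 5 trimethylsilyl enol ether of (S)-3-methyl-3-[1-(trimethylsilyl)ethenyl]cyclopentanone (enol double bond C3=C3a), via vinylalane 3 (not isolated), via aluminium enolate 4 (not isolated)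
Conditions: 2, i-Bu2AlH, hexanes, 55 °C; then 1, Cu(OTf)2 (5 mol %), chiral sulfonate-bearing NHC ligand (as imidazolinium salt, 5 mol %), THF, −78 to −30 °C; then Me3SiOTf, −78 °C
Reagents that add atoms: trimethylsilyl trifluoromethanesulfonate C[Si](C)(C)OS(=O)(=O)C(F)(F)F
Why: Copper–NHC-catalysed enantioselective conjugate addition of a silyl-substituted vinylaluminium (from hydroalumination of 2) to a β-substituted cyclic enone is an established route to all-carbon quaternary centres, the ligand setting C8a (S), and O-silylation of the aluminium enolate fixes the enolate towards C3a.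

Step 2
Reactants: 6 4-(trimethylsilyl)but-3-yn-1-ol
Product: 7 4-(trimethylsilyl)but-3-ynal
Conditions: Dess–Martin periodinane, NaHCO3, CH2Cl2, 0 °C; crude solution used at once
Reagents that add atoms: none
Why: Dess–Martin oxidation is neutral and fast, which should give the isomerisation-prone β,γ-alkynyl aldehyde without allene formation.

Step 3
Reactants: 5 trimethylsilyl enol ether; 7 4-(trimethylsilyl)but-3-ynal
Product: 10 (2S,3S)-2-[(1S)-1-hydroxy-4-(trimethylsilyl)but-3-yn-1-yl]-3-methyl-3-[1-(trimethylsilyl)ethenyl]cyclopentan-1-one, via lithium enolate 8 (not isolated), via chlorozinc enolate 9 (not isolated)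
Conditions: 5, MeLi, THF, 0 °C; ZnCl2, −78 °C; then 7, −78 °C; aq. NH4Cl
Reagents that add atoms: none
Why: Methyllithium cleaves the silyl enol ether to the regiodefined enolate, and the cyclic (E)-zinc enolate should add to 7 through a closed chair transition state (anti aldol, C4 S) on the face of C3a opposite the bulky silylvinyl group on C8a, which sets C3a (S) with the new chain trans to that group.

Step 4
Reactants: 10 aldol adduct
Product: 11 (1R,2S,3S)-2-[(1S)-1-hydroxy-4-(trimethylsilyl)but-3-yn-1-yl]-3-methyl-1-(propan-2-yl)-3-[1-(trimethylsilyl)ethenyl]cyclopentan-1-ol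
Conditions: i-PrMgCl (4 equiv), CeCl3 (anhydrous, 4 equiv), THF, −78 to −40 °C
Reagents that add atoms: isopropylmagnesium chloride CC(C)[Mg]Cl
Why: The organocerium reagent should add to the hindered, enolisable ketone without enolisation, reduction or retro-aldol cleavage, approaching C3 anti to the adjacent C3a side chain so that the new tertiary hydroxyl (C3 R) is cis to that chain (substrate-controlled 1,2-addition).

Step 5
Reactants: 11 diol with silylated alkyne
Product: 12 (1R,2S,3S)-2-[(1S)-1-hydroxybut-3-yn-1-yl]-3-methyl-1-(propan-2-yl)-3-[1-(trimethylsilyl)ethenyl]cyclopentan-1-ol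
Conditions: K2CO3, MeOH, rt
Reagents that add atoms: none
Why: Methanolysis removes the alkynyl silyl group only, because the vinylic C–Si bond is not cleaved under these conditions (protodesilylation of an alkynylsilane).

Step 6
Reactants: 12 alkynyl diol; 13 4-[(tert-butyldimethylsilyl)oxy]benzoic acid
Product: 14 (1S)-1-[(1S,2R,5S)-2-hydroxy-5-methyl-2-(propan-2-yl)-5-[1-(trimethylsilyl)ethenyl]cyclopentyl]but-3-yn-1-yl 4-[(tert-butyldimethylsilyl)oxy]benzoate
Conditions: EDC·HCl, DMAP, CH2Cl2, rt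
Reagents that add atoms: none
Why: Steglich esterification should acylate the secondary C4 hydroxyl while the tertiary C3 hydroxyl is too hindered to react, and no stereocentre is touched.

Step 7
Reactants: 14 C4 benzoate
Product: 16 (1S)-1-[(1S,2R,5S)-5-acetyl-2-hydroxy-5-methyl-2-(propan-2-yl)cyclopentyl]but-3-yn-1-yl 4-[(tert-butyldimethylsilyl)oxy]benzoate, via epoxysilane 15 (not isolated)
Conditions: mCPBA, NaHCO3, CH2Cl2, 0 °C; aq. Na2S2O3; then 0.5 M HClO4, THF/H2O, rt
Reagents that add atoms: 3-chloroperoxybenzoic acid OOC(=O)c1cccc(Cl)c1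
Why: Epoxidation of the vinylsilane followed by acid-promoted ring opening (β-silicon-stabilised cation) and loss of silicon turns the 1-silylvinyl group into a methyl ketone, a known unmasking of an acyl group that leaves the alkyne and the esters alone.

Step 8
Reactants: 16 methyl ketone
Product: 17 (1S)-1-[(1S,2R,5S)-5-methyl-2-(propan-2-yl)-2-[(triethylsilyl)oxy]-5-{1-[(triethylsilyl)oxy]ethenyl}cyclopentyl]but-3-yn-1-yl 4-[(tert-butyldimethylsilyl)oxy]benzoate
Conditions: Et3SiOTf (3 equiv), Et3N, CH2Cl2, −78 to 0 °C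
Reagents that add atoms: triethylsilyl trifluoromethanesulfonate CC[Si](CC)(CC)OS(=O)(=O)C(F)(F)F
Why: Soft enolisation gives the only possible enol ether of the methyl ketone (C8a is quaternary) and at the same time silylates the tertiary hydroxyl, which would otherwise add to the gold-activated alkyne.

Step 9
Reactants: 17 alkynyl silyl enol ether
Product: 19 (3R,3aS,4S,8aS)-6,8a-dimethyl-8-oxo-3-(propan-2-yl)-3-[(triethylsilyl)oxy]-1,2,3,3a,4,5,8,8a-octahydroazulen-4-yl 4-[(tert-butyldimethylsilyl)oxy]benzoate, via methylidene ketone 18 (not isolated)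
Conditions: [(2-biphenylyl)(t-Bu)2P]Au(NCMe)SbF6 (5 mol %), t-BuOH (1.2 equiv), CH2Cl2, rt; then Et3N, rt
Reagents that add atoms: none
Why: The cationic gold catalyst π-activates the terminal alkyne, the enol ether carbon C7 attacks the internal alkyne carbon C6 anti to gold, and t-BuOH takes the silyl group and protonates the vinyl–gold bond to give the exocyclic methylene ketone 18, after which mild base moves the alkene into conjugation through the dienolate. The closest known reaction type is the gold-catalysed Conia-ene-type carbocyclisation of alkynyl silyl enol ethers, which is known to give methylenecycloheptanes. The seven-membered ring closes in the 7-exo-dig mode. No stereocentre is formed: C3, C3a, C4 and C8a are carried over, and the trans ring fusion follows from the trans arms of 17. The step needs C-attack at C6 in preference to attack at the terminal carbon (8-endo) or O-attack by the benzoate carbonyl, which the exo preference of a tethered terminal alkyne and the higher nucleophilicity of the enol ether should secure, the tertiary oxygen being silylated. The alkene should end at C6=C7 because only this position is conjugated with C8=O, and Et3N in place of a stronger base should avoid vinylogous elimination of the C4 ester.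

Step 10
Reactants: 19 bicyclic enone
Product: 20 (3R,3aS,4S,8S,8aS)-8-hydroxy-6,8a-dimethyl-3-(propan-2-yl)-3-[(triethylsilyl)oxy]-1,2,3,3a,4,5,8,8a-octahydroazulen-4-yl 4-[(tert-butyldimethylsilyl)oxy]benzoate
Conditions: NaBH4, CeCl3·7H2O, MeOH, −40 °C
Reagents that add atoms: none
Why: Luche reduction gives 1,2-reduction of the enone, and hydride should attack C8 from the face opposite the angular C8a methyl group, placing the new hydroxyl cis to that methyl (C8 S).

Step 11
Reactants: 20 allylic alcohol; 21 angelic acid ((Z)-2-methylbut-2-enoic acid)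
Product: 23 (3R,3aS,4S,8S,8aS)-6,8a-dimethyl-8-{[(2Z)-2-methylbut-2-enoyl]oxy}-3-(propan-2-yl)-3-[(triethylsilyl)oxy]-1,2,3,3a,4,5,8,8a-octahydroazulen-4-yl 4-[(tert-butyldimethylsilyl)oxy]benzoate, via mixed anhydride 22 (not isolated)
Conditions: 21, 2,4,6-trichlorobenzoyl chloride, Et3N, toluene, rt; then 20, toluene, 80 °C
Reagents that add atoms: none
Why: Yamaguchi esterification through the mixed anhydride acylates hindered secondary alcohols, and running it without DMAP should keep the (Z)-geometry of the angelate, while the tertiary oxygen is protected and C8 is not affected.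

Step 12
Reactants: 23 bis-silylated diester
Product: 24 target, (3R,3aS,4S,8S,8aS)-3-hydroxy-6,8a-dimethyl-8-{[(2Z)-2-methylbut-2-enoyl]oxy}-3-(propan-2-yl)-1,2,3,3a,4,5,8,8a-octahydroazulen-4-yl 4-hydroxybenzoate
Conditions: HF·pyridine, pyridine, THF, 0 °C to rt
Reagents that add atoms: none
Why: Buffered HF·pyridine should cleave the aryl silyl ether and the tertiary triethylsilyl ether by fluoride-mediated desilylation without touching the two esters or the (Z)-enoate.

Compound list
1 | 3-methylcyclopent-2-en-1-one | CC1=CC(=O)CC1 | starting material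
2 | ethynyl(trimethyl)silane | C#C[Si](C)(C)C | starting material
3 | bis(2-methylpropyl)[1-(trimethylsilyl)ethenyl]alane (not isolated) | CC(C)C[Al](CC(C)C)C(=C)[Si](C)(C)C | intermediate
4 | diisobutylaluminium enolate of (S)-3-methyl-3-[1-(trimethylsilyl)ethenyl]cyclopentanone, enolate C3=C3a (not isolated) | CC(C)C[Al](CC(C)C)OC1=C[C@](C(=C)[Si](C)(C)C)(C)CC1 | intermediate
5 | trimethyl({(3S)-3-methyl-3-[1-(trimethylsilyl)ethenyl]cyclopent-1-en-1-yl}oxy)silane | C[Si](C)(C)OC1=C[C@](C(=C)[Si](C)(C)C)(C)CC1 | intermediate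
6 | 4-(trimethylsilyl)but-3-yn-1-ol | C[Si](C)(C)C#CCCO | starting material
7 | 4-(trimethylsilyl)but-3-ynal | C[Si](C)(C)C#CCC=O | intermediate
8 | lithium enolate corresponding to 5 (not isolated) | [Li]OC1=C[C@](C(=C)[Si](C)(C)C)(C)CC1 | intermediate
9 | chlorozinc enolate corresponding to 5 (not isolated) | Cl[Zn]OC1=C[C@](C(=C)[Si](C)(C)C)(C)CC1 | intermediate
10 | (2S,3S)-2-[(1S)-1-hydroxy-4-(trimethylsilyl)but-3-yn-1-yl]-3-methyl-3-[1-(trimethylsilyl)ethenyl]cyclopentan-1-one | C[Si](C)(C)C#CC[C@H](O)[C@@H]1[C@](C(=C)[Si](C)(C)C)(C)CCC1=O | intermediate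
11 | (1R,2S,3S)-2-[(1S)-1-hydroxy-4-(trimethylsilyl)but-3-yn-1-yl]-3-methyl-1-(propan-2-yl)-3-[1-(trimethylsilyl)ethenyl]cyclopentan-1-ol | C[Si](C)(C)C#CC[C@H](O)[C@@H]1[C@](C(=C)[Si](C)(C)C)(C)CC[C@@]1(O)C(C)C | intermediate
12 | (1R,2S,3S)-2-[(1S)-1-hydroxybut-3-yn-1-yl]-3-methyl-1-(propan-2-yl)-3-[1-(trimethylsilyl)ethenyl]cyclopentan-1-ol | C#CC[C@H](O)[C@@H]1[C@](C(=C)[Si](C)(C)C)(C)CC[C@@]1(O)C(C)C | intermediate
13 | 4-[(tert-butyldimethylsilyl)oxy]benzoic acid | CC(C)(C)[Si](C)(C)Oc1ccc(cc1)C(=O)O | starting material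
14 | (1S)-1-[(1S,2R,5S)-2-hydroxy-5-methyl-2-(propan-2-yl)-5-[1-(trimethylsilyl)ethenyl]cyclopentyl]but-3-yn-1-yl 4-[(tert-butyldimethylsilyl)oxy]benzoate | C#CC[C@H](OC(=O)c2ccc(O[Si](C)(C)C(C)(C)C)cc2)[C@@H]1[C@](C(=C)[Si](C)(C)C)(C)CC[C@@]1(O)C(C)C | intermediate
15 | epoxysilane of 14, 2-(trimethylsilyl)oxiran-2-yl group at C8a, either epoxide configuration (not isolated) | C#CC[C@H](OC(=O)c2ccc(O[Si](C)(C)C(C)(C)C)cc2)[C@@H]1[C@](C3(CO3)[Si](C)(C)C)(C)CC[C@@]1(O)C(C)C | intermediate
16 | (1S)-1-[(1S,2R,5S)-5-acetyl-2-hydroxy-5-methyl-2-(propan-2-yl)cyclopentyl]but-3-yn-1-yl 4-[(tert-butyldimethylsilyl)oxy]benzoate | C#CC[C@H](OC(=O)c2ccc(O[Si](C)(C)C(C)(C)C)cc2)[C@@H]1[C@](C(C)=O)(C)CC[C@@]1(O)C(C)C | intermediate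
17 | (1S)-1-[(1S,2R,5S)-5-methyl-2-(propan-2-yl)-2-[(triethylsilyl)oxy]-5-{1-[(triethylsilyl)oxy]ethenyl}cyclopentyl]but-3-yn-1-yl 4-[(tert-butyldimethylsilyl)oxy]benzoate | C#CC[C@H](OC(=O)c2ccc(O[Si](C)(C)C(C)(C)C)cc2)[C@@H]1[C@](C(=C)O[Si](CC)(CC)CC)(C)CC[C@@]1(O[Si](CC)(CC)CC)C(C)C | intermediate
18 | (3R,3aS,4S,8aS)-8a-methyl-6-methylidene-8-oxo-3-(propan-2-yl)-3-[(triethylsilyl)oxy]decahydroazulen-4-yl 4-[(tert-butyldimethylsilyl)oxy]benzoate (not isolated) | O=C1CC(=C)C[C@H](OC(=O)c3ccc(O[Si](C)(C)C(C)(C)C)cc3)[C@@H]2[C@]1(C)CC[C@@]2(O[Si](CC)(CC)CC)C(C)C | intermediate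
19 | (3R,3aS,4S,8aS)-6,8a-dimethyl-8-oxo-3-(propan-2-yl)-3-[(triethylsilyl)oxy]-1,2,3,3a,4,5,8,8a-octahydroazulen-4-yl 4-[(tert-butyldimethylsilyl)oxy]benzoate | O=C1C=C(C)C[C@H](OC(=O)c3ccc(O[Si](C)(C)C(C)(C)C)cc3)[C@@H]2[C@]1(C)CC[C@@]2(O[Si](CC)(CC)CC)C(C)C | intermediate
20 | (3R,3aS,4S,8S,8aS)-8-hydroxy-6,8a-dimethyl-3-(propan-2-yl)-3-[(triethylsilyl)oxy]-1,2,3,3a,4,5,8,8a-octahydroazulen-4-yl 4-[(tert-butyldimethylsilyl)oxy]benzoate | O[C@H]1C=C(C)C[C@H](OC(=O)c3ccc(O[Si](C)(C)C(C)(C)C)cc3)[C@@H]2[C@]1(C)CC[C@@]2(O[Si](CC)(CC)CC)C(C)C | intermediate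
21 | angelic acid, (Z)-2-methylbut-2-enoic acid | C/C=C(/C)C(=O)O | starting material
22 | (Z)-2-methylbut-2-enoic 2,4,6-trichlorobenzoic anhydride (not isolated) | C/C=C(/C)C(=O)OC(=O)c1c(Cl)cc(Cl)cc1Cl | intermediate
23 | (3R,3aS,4S,8S,8aS)-6,8a-dimethyl-8-{[(2Z)-2-methylbut-2-enoyl]oxy}-3-(propan-2-yl)-3-[(triethylsilyl)oxy]-1,2,3,3a,4,5,8,8a-octahydroazulen-4-yl 4-[(tert-butyldimethylsilyl)oxy]benzoate | C/C=C(/C)C(=O)O[C@H]1C=C(C)C[C@H](OC(=O)c3ccc(O[Si](C)(C)C(C)(C)C)cc3)[C@@H]2[C@]1(C)CC[C@@]2(O[Si](CC)(CC)CC)C(C)C | intermediate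
24 | (3R,3aS,4S,8S,8aS)-3-hydroxy-6,8a-dimethyl-8-{[(2Z)-2-methylbut-2-enoyl]oxy}-3-(propan-2-yl)-1,2,3,3a,4,5,8,8a-octahydroazulen-4-yl 4-hydroxybenzoate | C/C=C(/C)C(=O)O[C@H]1C=C(C)C[C@H](OC(=O)c2ccc(O)cc2)[C@@H]2[C@]1(C)CC[C@@]2(O)C(C)C | target

Total step count: 12. Longest linear sequence: 11 steps (steps 1 and 3 to 12, from 3-methylcyclopent-2-en-1-one); step 2 is a one-step branch.

Steps most likely to fail

Step 9. The gold-activated alkyne may be intercepted by the C4 benzoate carbonyl or by traces of water (net hydration), the enol ether may be protodesilylated before the C–C bond forms, or the C4 ester may be lost by vinylogous elimination during the alkene migration. The fallback gives up π-acid catalysis for carbonyl condensation and sets out from 16. Markovnikov hydration of the alkyne (Ph3PAuNTf2 2 mol %, H2O, 1,4-dioxane, 60 °C) should give the diketone (1S)-1-[(1S,2R,5S)-5-acetyl-2-hydroxy-5-methyl-2-(propan-2-yl)cyclopentyl]-3-oxobutyl 4-[(tert-butyldimethylsilyl)oxy]benzoate F1. Acid-catalysed intramolecular aldol condensation (TsOH·H2O 0.2 equiv, benzene, 60 °C) should then join the enol of the C8 acetyl group to the unhindered C6 ketone; the other modes need attack on the neopentyl C8 carbonyl or a trans-fused bicyclo[3.3.0]octane. This gives the hydroxy enone (3R,3aS,4S,8aS)-3-hydroxy-6,8a-dimethyl-8-oxo-3-(propan-2-yl)-1,2,3,3a,4,5,8,8a-octahydroazulen-4-yl 4-[(tert-butyldimethylsilyl)oxy]benzoate F2. Silylation of its tertiary hydroxyl (Et3SiOTf, 2,6-lutidine, CH2Cl2, −78 °C) comes back to the route at 19.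

Step 3. The zinc enolate may be quenched by proton transfer from the acidic α-methylene of ynal 7 (loss of the regiodefined enolate, isomerisation of 7 to the allenal), or the chair transition state may give poor anti/syn control at C4. The fallback sets out from 5 and 7 and no longer relies on the aldol to fix C4. A non-basic Mukaiyama aldol (BF3·OEt2, CH2Cl2, −78 °C) avoids the proton transfer; whatever amount of the C4 epimer (2S,3S)-2-[(1R)-1-hydroxy-4-(trimethylsilyl)but-3-yn-1-yl]-3-methyl-3-[1-(trimethylsilyl)ethenyl]cyclopentan-1-one F3 it gives is not discarded. F3 is taken through the conditions of steps 4 and 5 to the C4-epimeric diol with silylated alkyne F4 and the C4-epimeric alkynyl diol F5. Mitsunobu esterification of F5 with 13 (PPh3, DIAD, toluene, 0 °C to rt) should then install the benzoate with inversion at C4 and come back to the route at 14.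

Step 11. Acylation of the neopentyl-type C8 alcohol may be so slow that Z-to-E isomerisation of the activated angelate (tiglate formation) competes. The fallback builds the (Z)-enoate on the molecule and sets out from 20. Esterification with 2-[bis(2,2,2-trifluoroethoxy)phosphoryl]propanoic acid (EDC·HCl, DMAP, CH2Cl2) should give the C8 2-[bis(2,2,2-trifluoroethoxy)phosphoryl]propanoate F6. Still–Gennari olefination of F6 with acetaldehyde (KN(SiMe3)2, 18-crown-6, THF, −78 °C) should give the (Z)-2-methylbut-2-enoate and come back to the route at 23.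

Further compounds
F1 | step 9 | (1S)-1-[(1S,2R,5S)-5-acetyl-2-hydroxy-5-methyl-2-(propan-2-yl)cyclopentyl]-3-oxobutyl 4-[(tert-butyldimethylsilyl)oxy]benzoate | CC(=O)C[C@H](OC(=O)c2ccc(O[Si](C)(C)C(C)(C)C)cc2)[C@@H]1[C@](C(C)=O)(C)CC[C@@]1(O)C(C)C
F2 | step 9 | (3R,3aS,4S,8aS)-3-hydroxy-6,8a-dimethyl-8-oxo-3-(propan-2-yl)-1,2,3,3a,4,5,8,8a-octahydroazulen-4-yl 4-[(tert-butyldimethylsilyl)oxy]benzoate | O=C1C=C(C)C[C@H](OC(=O)c3ccc(O[Si](C)(C)C(C)(C)C)cc3)[C@@H]2[C@]1(C)CC[C@@]2(O)C(C)C
F3 | step 3 | (2S,3S)-2-[(1R)-1-hydroxy-4-(trimethylsilyl)but-3-yn-1-yl]-3-methyl-3-[1-(trimethylsilyl)ethenyl]cyclopentan-1-one | C[Si](C)(C)C#CC[C@@H](O)[C@@H]1[C@](C(=C)[Si](C)(C)C)(C)CCC1=O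
F4 | step 3 | (1R,2S,3S)-2-[(1R)-1-hydroxy-4-(trimethylsilyl)but-3-yn-1-yl]-3-methyl-1-(propan-2-yl)-3-[1-(trimethylsilyl)ethenyl]cyclopentan-1-ol | C[Si](C)(C)C#CC[C@@H](O)[C@@H]1[C@](C(=C)[Si](C)(C)C)(C)CC[C@@]1(O)C(C)C
F5 | step 3 | (1R,2S,3S)-2-[(1R)-1-hydroxybut-3-yn-1-yl]-3-methyl-1-(propan-2-yl)-3-[1-(trimethylsilyl)ethenyl]cyclopentan-1-ol | C#CC[C@@H](O)[C@@H]1[C@](C(=C)[Si](C)(C)C)(C)CC[C@@]1(O)C(C)C
F6 | step 11 | (3R,3aS,4S,8S,8aS)-8-({2-[bis(2,2,2-trifluoroethoxy)phosphoryl]propanoyl}oxy)-6,8a-dimethyl-3-(propan-2-yl)-3-[(triethylsilyl)oxy]-1,2,3,3a,4,5,8,8a-octahydroazulen-4-yl 4-[(tert-butyldimethylsilyl)oxy]benzoate, either configuration at the phosphonate carbon | CC(P(=O)(OCC(F)(F)F)OCC(F)(F)F)C(=O)O[C@H]1C=C(C)C[C@H](OC(=O)c3ccc(O[Si](C)(C)C(C)(C)C)cc3)[C@@H]2[C@]1(C)CC[C@@]2(O[Si](CC)(CC)CC)C(C)C
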